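**Assumption:** The SMILES corresponds to (7R,8R,8'R) (THF numbering 2R,3R,4R). The aryl and benzyl groups are cis on the ring, and the methyl is trans to both. Facial selectivity in steps 4 and 8 follows the standard chelated-imide models, using the (R)-4-benzyloxazolidinone auxiliary.

## Retrosynthetic overview
1. The THF ring is closed last, by C7–O bond formation. This is the new step: a free-phenol-gated dehydrogenative C(sp3)–H etherification through a p-quinone methide, which sets C7 trans to the C8 methyl.
2. The precursor is the acyclic alcohol (2R,3S)-2-(syringylmethyl)-3-methyl-4-guaiacylbutan-1-ol. Its two stereocentres come from one (R)-benzyloxazolidinone imide: Cu-mediated methyl 1,4-addition sets C8, then Evans benzylation sets C8'.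
3. The enoyl imide is made by cross-metathesis of MOM-eugenol with N-acryloyl-(R)-4-benzyloxazolidinone.
4. The syringyl benzyl bromide is made from syringaldehyde. The only ring constructed is the THF; both arenes come from commercial materials.

## Route

**Step 1**
Reactants: 1 (R)-4-benzyloxazolidin-2-one
Product: 2 (R)-3-acryloyl-4-benzyloxazolidin-2-one
Conditions: nBuLi, THF, –78 °C; then acryloyl chloride, –78 → 0 °C
Reagents that add atoms: acryloyl chloride, C=CC(=O)Cl
Why: N-acylation of the lithiated oxazolidinone attaches the acryloyl group, giving the metathesis partner.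

**Step 2**
Reactants: 3 eugenol
Product: 4 MOM-eugenol
Conditions: MOMCl, iPr2NEt, CH2Cl2, 0 °C → rt
Reagents that add atoms: MOMCl, COCCl
Why: Masking the phenol as a MOM ether keeps it from quenching the Grignard and the enolate later, and it is removable with acid.

**Step 3**
Reactants: 4 MOM-eugenol; 2 N-acryloyl imide (2 equiv)
Product: 5 (E)-4-aryl-but-2-enoyl imide
Conditions: Hoveyda–Grubbs II (5 mol%), 1,4-benzoquinone (10 mol%), CH2Cl2, 40 °C
Reagents that add atoms: none (ethylene is lost)
Why: Cross-metathesis of a type I allylarene with an electron-poor acrylimide gives the E-enoyl imide; benzoquinone suppresses Ru–H isomerization of the allylarene.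

**Step 4**
Reactants: 5
Product: 6 (R)-4-benzyl-3-[(S)-4-aryl-3-methylbutanoyl]oxazolidin-2-one
Conditions: MeMgBr, CuBr·SMe2, THF/Me2S, –78 → –40 °C
Reagents that add atoms: MeMgBr, C[Mg]Br
Why: This is a Hruby/Evans Cu-catalysed 1,4-addition. Methyl adds to the Mg-chelated s-cis enoyl imide on the face opposite the C4 benzyl, which sets C8 as (S) in this intermediate.

**Step 5**
Reactants: 7 syringaldehyde
Product: 8 4-(benzyloxy)-3,5-dimethoxybenzaldehyde
Conditions: BnBr, K2CO3, DMF, 60 °C
Reagents that add atoms: BnBr, BrCc1ccccc1
Why: Williamson O-benzylation of the phenol.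

**Step 6**
Reactants: 8
Product: 9 (4-(benzyloxy)-3,5-dimethoxyphenyl)methanol
Conditions: NaBH4, MeOH/THF, 0 °C
Reagents that add atoms: none
Why: Chemoselective aldehyde reduction.

**Step 7**
Reactants: 9
Product: 10 4-(benzyloxy)-3,5-dimethoxybenzyl bromide
Conditions: PBr3, Et2O, 0 °C, 30 min; use crude immediately
Reagents that add atoms: PBr3, BrP(Br)Br
Why: Conversion of the benzylic alcohol to the bromide with PBr3, which gives the electrophile for Evans alkylation.

**Step 8**
Reactants: 6; 10
Product: 11 (R)-4-benzyl-3-[(2R,3S)-2-(syringylmethyl, O-Bn)-3-methyl-4-(4-MOMO-3-MeO-phenyl)butanoyl]oxazolidin-2-one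
Conditions: NaHMDS, THF, –78 °C, 45 min; then 10, –78 → –30 °C
Reagents that add atoms: none (10 is the named reactant)
Why: Evans alkylation of the Na (Z)-enolate. The benzyl bromide attacks anti to the C4 benzyl, setting C8' as (R); the C8 centre is not touched.

**Step 9**
Reactants: 11
Product: 12 (2R,3S)-2-[(4-benzyloxy-3,5-dimethoxyphenyl)methyl]-3-methyl-4-(3-methoxy-4-MOMO-phenyl)butan-1-ol (the auxiliary 1 is recovered)
Conditions: LiBH4, MeOH (2 equiv), Et2O, 0 °C → rt
Reagents that add atoms: none
Why: Reductive removal of the auxiliary to the primary alcohol; the MOM and benzyl ethers are inert and neither stereocentre is epimerizable under these conditions.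

**Step 10**
Reactants: 12
Product: 13 (2R,3S)-alcohol with free guaiacyl phenol
Conditions: 3 M HCl, THF/MeOH 1:1, 50 °C, 4 h
Reagents that add atoms: none
Why: Acidolysis of the aryl MOM acetal unmasks the phenol, which the next step needs; the benzyl aryl ether and primary alcohol survive.

**Step 11**
Reactants: 13
Product: 14 (7R,8R,8'R)-THF with syringyl O-benzyl ether
Conditions: DDQ (1.1 equiv), CH2Cl2 (0.01 M), 4 Å MS, 0 °C → rt, 2 h
Reagents that add atoms: none
Why: Proposed new method: the free guaiacyl phenol is dehydrogenated by DDQ to the p-quinone methide at C7 (phenol oxidation is much faster than oxidation of the benzyl-protected syringyl ring or of the primary alcohol). The tethered CH2OH then adds in a 5-exo oxa-Michael fashion, trans to the C8 methyl, and the QM/DDQH2 equilibration favours the all-trans-type (7,8-trans, 8,8'-trans) THF. The closest known reactions are DDQ dehydrogenation of 4-alkylphenols to p-QMs with oxa-Michael trapping, and the biosynthetic lignan THF closures; the new aspect is chemoselective dehydrogenative C(sp3)–H etherification of a stereodefined acyclic 1,4-diaryl-butanol carrying several electron-rich arenes, with C7 set by ring closure.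

**Step 12**
Reactants: 14
Product: 15 target
Conditions: H2 (1 atm), 10% Pd/C, EtOAc/EtOH, rt, 1 h
Reagents that add atoms: none
Why: Hydrogenolysis of the syringyl benzyl ether releases the phenol, and all three stereocentres are untouched.

## Compound list
1 | (R)-4-benzyloxazolidin-2-one | O=C1N[C@H](Cc2ccccc2)CO1 | starting material
2 | (R)-3-acryloyl-4-benzyloxazolidin-2-one | C=CC(=O)N1[C@H](Cc2ccccc2)COC1=O | intermediate
3 | eugenol | C=CCc1ccc(O)c(OC)c1 | starting material
4 | MOM-eugenol | C=CCc1ccc(OCOC)c(OC)c1 | intermediate
5 | (E)-enoyl imide | COCOc1ccc(C/C=C/C(=O)N2[C@H](Cc3ccccc3)COC2=O)cc1OC | intermediate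
6 | (S)-3-methyl-4-aryl butanoyl imide | COCOc1ccc(C[C@H](C)CC(=O)N2[C@H](Cc3ccccc3)COC2=O)cc1OC | intermediate
7 | syringaldehyde | COc1cc(C=O)cc(OC)c1O | starting material
8 | 4-(benzyloxy)-3,5-dimethoxybenzaldehyde | COc1cc(C=O)cc(OC)c1OCc1ccccc1 | intermediate
9 | (4-(benzyloxy)-3,5-dimethoxyphenyl)methanol | COc1cc(CO)cc(OC)c1OCc1ccccc1 | intermediate
10 | 4-(benzyloxy)-3,5-dimethoxybenzyl bromide | COc1cc(CBr)cc(OC)c1OCc1ccccc1 | intermediate
11 | alkylated imide | COCOc1ccc(C[C@H](C)[C@@H](Cc2cc(OC)c(OCc3ccccc3)c(OC)c2)C(=O)N2[C@H](Cc3ccccc3)COC2=O)cc1OC | intermediate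
12 | (2R,3S)-MOM-protected alcohol | COCOc1ccc(C[C@H](C)[C@@H](Cc2cc(OC)c(OCc3ccccc3)c(OC)c2)CO)cc1OC | intermediate
13 | (2R,3S)-phenol alcohol | COc1cc(C[C@H](C)[C@@H](Cc2cc(OC)c(OCc3ccccc3)c(OC)c2)CO)ccc1O | intermediate
14 | O-benzyl THF | COc1cc([C@@H]2OC[C@H](Cc3cc(OC)c(OCc4ccccc4)c(OC)c3)[C@H]2C)ccc1O | intermediate
15 | CID53359708 | COc1cc([C@@H]2OC[C@H](Cc3cc(OC)c(O)c(OC)c3)[C@H]2C)ccc1O | target

## Totals
- Total steps: 12.
- Longest linear sequence: 8 steps (eugenol → 4 → 5 → 6 → 11 → 12 → 13 → 14 → 15, or equally syringaldehyde → 8 → 9 → 10 → 11 → 12 → 13 → 14 → 15).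

## Three steps most likely to fail
1. **Step 11 (proposed new method).** The QM may tautomerize to the 4-alkenylphenol, which destroys C8; over-oxidation is also possible, and C-attack by the syringyl ring (aryltetralin formation) competes. Fallback: benzylate the phenol of 13 (BnBr, K2CO3), then run a Suárez alkoxy-radical 1,5-HAT cycloetherification (PhI(OAc)2, I2, hν), which is a radical rather than QM mechanism, followed by H2/Pd-C to remove both benzyls.
2. **Step 4.** The diastereoselectivity or facial sense of the Cu-mediated methyl addition may fall short, which would give the wrong 8,8' relationship after step 8. Fallback: use catalyst control instead, with a Cu/Josiphos asymmetric MeMgBr 1,4-addition to the corresponding (E)-enoate, then attach the (R)-auxiliary to the resulting acid and carry out the Evans benzylation.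
3. **Step 3.** Cross-metathesis may suffer allylarene isomerization or low conversion. Fallback: build 5 by a Horner–Wadsworth–Emmons route from the MOM-protected homovanillic aldehyde with triethyl phosphonoacetate, then saponify and acylate lithiated 1 through the pivaloyl mixed anhydride.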